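The route rests on cutting the 1,2-dioxane ring twice (numbering from the lactone carbonyl C1): at the O–C6 bond and at the C3–C4 bond that the ring shares with the γ-lactone. What remains is a three-atom O–O–C3 piece, a hydroperoxy acetal carrying the acetate arm, and a C4–C5–C6 piece, a tertiary allylic alcohol whose C4 is a (Z)-vinylsilane. One acid-promoted operation alkylates the hydroperoxide at the tertiary allylic carbon C6 and closes the ring by ipso attack of C4 on the peroxycarbenium ion at C3, a formal [3+3] annulation. Its C4=C5 alkene then delivers the lactone oxygen to C4, exploiting the 1,3-spacing of the oxygen-bearing quaternary carbons C4 and C6 across C5.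

Key step: step 4

Remark: the annulation creates C3 and C6 from planar cations and is not expected to be enantioselective, so the route resolves its product once, directly after the key step (step 5).

Step 1
Reactants: 1 dec-9-en-2-one; 2 prop-1-yn-1-ylmagnesium bromide
Product: 3 4-methyldodec-11-en-2-yn-4-ol (racemic)
Conditions: THF, 0 °C to rt; aq. NH4Cl
Reagents that add atoms: none
Why: Nucleophilic 1,2-addition of an alkynyl Grignard reagent to the methyl ketone should give the tertiary propargylic alcohol; the carbinol centre forms as a racemate, which is of no consequence because it is ionised in step 4.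

Step 2
Reactants: 3 4-methyldodec-11-en-2-yn-4-ol
Product: 4 (Z)-4-methyl-2-(triethylsilyl)dodeca-2,11-dien-4-ol (racemic)
Conditions: Et3SiH (1.2 equiv), [Cp*Ru(MeCN)3]PF6 (2 mol %), CH2Cl2, 0 °C to rt
Reagents that add atoms: triethylsilane, CC[SiH](CC)CC
Why: Ruthenium-catalysed trans-hydrosilylation of the internal propargylic alcohol should place silicon on the alkyne carbon remote from the hydroxyl and add H and Si anti, so that silicon and the carbinol carbon end up cis (Z), the geometry needed for ring closure in step 4; no stereocentre is formed.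

Step 3
Reactants: 5 tert-butyl but-3-enoate
Product: 7 tert-butyl 3-hydroperoxy-3-methoxypropanoate (racemic), via carbonyl oxide 6 (not isolated)
Conditions: O3, CH2Cl2/MeOH (4:1), −78 °C; N2 purge, no reductive work-up
Reagents that add atoms: ozone, [O-][O+]=O; methanol, CO
Why: Ozonolysis in methanol: cycloreversion of the primary ozonide should give formaldehyde and carbonyl oxide 6, which methanol traps as the α-methoxy hydroperoxide; its acetal centre is racemic and is erased in step 4.

Step 4
Reactants: 4 (Z)-4-methyl-2-(triethylsilyl)dodeca-2,11-dien-4-ol; 7 tert-butyl 3-hydroperoxy-3-methoxypropanoate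
Product: 10 tert-butyl 2-[4,6-dimethyl-6-(oct-7-en-1-yl)-3,6-dihydro-1,2-dioxin-3-yl]acetate (all four stereoisomers), via mixed peroxyacetal 8 (not isolated), via peroxycarbenium ion 9 (not isolated)
Conditions: 7 (1.5 equiv), TMSOTf (0.3 equiv), 4 Å molecular sieves, CH2Cl2, −78 to −30 °C; pH 7 buffer
Reagents that add atoms: none
Why: Proposed new method: the acid first ionises the tertiary allylic alcohol 4 to an allyl cation that the hydroperoxide oxygen of 7 captures at the tertiary terminus C6 (the silicon-bearing terminus is disfavoured), giving 8; loss of methoxide then gives peroxycarbenium ion 9, which the vinylsilane attacks at its silicon-bearing carbon C4 to form C3–C4 and a β-silyl cation that sheds the silyl group, leaving the ring C4=C5 alkene. The closest known reaction types are the acid-catalysed alkylation of hydroperoxides by tertiary alcohols, the Lewis acid-mediated cyclisation of unsaturated peroxyacetals through peroxycarbenium ions, and vinylsilane-terminated (silyl-Prins) oxocarbenium cyclisations. The dihydrodioxine ring closes in a 6-endo-trig mode with both vinylsilane carbons inside the ring, which the Z geometry (silicon cis to C6) makes possible. C3 and C6 are both created here, C6 from a planar allyl cation and C3 from a planar peroxycarbenium ion, so no absolute control is expected and, with methyl and alkyl so alike at C6, no useful relative control either; the isomers are separated in step 5. The step needs the alcohol to ionise before the acetal, which the far greater stability of the tertiary allylic cation at −78 °C should secure, and needs the vinylsilane to outcompete the terminal alkene, which intramolecularity and the β-silicon effect should secure.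

Step 5
Reactants: 10 tert-butyl 2-[4,6-dimethyl-6-(oct-7-en-1-yl)-3,6-dihydro-1,2-dioxin-3-yl]acetate (all four stereoisomers)
Product: 11 tert-butyl 2-[(3R,6S)-4,6-dimethyl-6-(oct-7-en-1-yl)-3,6-dihydro-1,2-dioxin-3-yl]acetate
Conditions: preparative HPLC, amylose tris(3,5-dimethylphenylcarbamate) stationary phase, hexane/i-PrOH
Reagents that add atoms: none
Why: Chromatographic resolution on a chiral stationary phase: because step 4 sets C3 and C6 without absolute control, the (3R,6S) isomer (acetate arm and octenyl chain cis) is taken from the four stereoisomers here, before more material is invested.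

Step 6
Reactants: 11 tert-butyl 2-[(3R,6S)-4,6-dimethyl-6-(oct-7-en-1-yl)-3,6-dihydro-1,2-dioxin-3-yl]acetate
Product: 12 (3S,4R,4aS,7aR)-4-iodo-3,4a-dimethyl-3-(oct-7-en-1-yl)tetrahydrofuro[3,2-c][1,2]dioxin-6-one (cis-fused iodolactone, iodine trans to the lactone oxygen)
Conditions: I2 (3 equiv), NaHCO3, MeCN, 0 °C, dark; aq. Na2S2O3
Reagents that add atoms: iodine, II
Why: Iodolactonisation (5-exo-trig, anti addition): the ester carbonyl tethered at C3 can reach the iodonium ion of the C4=C5 alkene only from the face of its own arm, so the new C4–O bond is cis to the C3 arm (cis ring fusion, C4 set by C3), iodine ends up trans on C5, and the tert-butyl group leaves as isobutene.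

Step 7
Reactants: 12 (3S,4R,4aS,7aR)-4-iodo-3,4a-dimethyl-3-(oct-7-en-1-yl)tetrahydrofuro[3,2-c][1,2]dioxin-6-one
Product: 13 (3S,4aR,7aR)-3,4a-dimethyl-3-(oct-7-en-1-yl)tetrahydrofuro[3,2-c][1,2]dioxin-6-one
Conditions: Bu3SnH (5 equiv), Et3B (0.2 equiv), air, toluene, 0 °C
Reagents that add atoms: none
Why: Radical chain dehalogenation with tributyltin hydride removes the C5 stereocentre and should leave C3, C4 and C6 untouched; a high stannane concentration at 0 °C is chosen so that hydrogen transfer outruns attack of the C5 radical on the neighbouring peroxide.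

Step 8
Reactants: 13 (3S,4aR,7aR)-3,4a-dimethyl-3-(oct-7-en-1-yl)tetrahydrofuro[3,2-c][1,2]dioxin-6-one; 14 4,4,5,5-tetramethyl-2-vinyl-1,3,2-dioxaborolane
Product: 15 (3S,4aR,7aR)-3,4a-dimethyl-3-[(E)-8-(4,4,5,5-tetramethyl-1,3,2-dioxaborolan-2-yl)oct-7-en-1-yl]tetrahydrofuro[3,2-c][1,2]dioxin-6-one
Conditions: 14 (4 equiv), second-generation Grubbs catalyst RuCl2(=CHPh)(PCy3)(SIMes) (5 mol %), CH2Cl2, 40 °C
Reagents that add atoms: none
Why: Olefin cross-metathesis of the terminal alkene with the vinylboronate should give the (E)-alkenylboronate under thermodynamic control; dialkyl peroxides are tolerated by the ruthenium carbene and no stereocentre is touched.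

Step 9
Reactants: 15 (3S,4aR,7aR)-3,4a-dimethyl-3-[(E)-8-(4,4,5,5-tetramethyl-1,3,2-dioxaborolan-2-yl)oct-7-en-1-yl]tetrahydrofuro[3,2-c][1,2]dioxin-6-one; 16 (E)-(2-bromovinyl)benzene
Product: 17 plakortolide Q, (3S,4aR,7aR)-3,4a-dimethyl-3-[(7E,9E)-10-phenyldeca-7,9-dien-1-yl]tetrahydrofuro[3,2-c][1,2]dioxin-6-one
Conditions: Pd(PPh3)4 (5 mol %), K3PO4 (2 equiv), THF/H2O (10:1), 40 °C
Reagents that add atoms: none
Why: Suzuki–Miyaura coupling proceeds with retention at both alkenyl partners and should give the (7E,9E)-diene, completing the side chain without touching C3, C4 or C6.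

Compound list
1 | dec-9-en-2-one | CC(=O)CCCCCCC=C | starting material
2 | prop-1-yn-1-ylmagnesium bromide | CC#C[Mg]Br | starting material
3 | 4-methyldodec-11-en-2-yn-4-ol (racemic) | CC#CC(C)(O)CCCCCCC=C | intermediate
4 | (Z)-4-methyl-2-(triethylsilyl)dodeca-2,11-dien-4-ol (racemic; silicon cis to the carbinol carbon) | C/C([Si](CC)(CC)CC)=C/C(C)(O)CCCCCCC=C | intermediate
5 | tert-butyl but-3-enoate | C=CCC(=O)OC(C)(C)C | starting material
6 | carbonyl oxide of tert-butyl 3-oxopropanoate (not isolated) | [O-][O+]=CCC(=O)OC(C)(C)C | intermediate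
7 | tert-butyl 3-hydroperoxy-3-methoxypropanoate (racemic) | COC(OO)CC(=O)OC(C)(C)C | intermediate
8 | tert-butyl 3-methoxy-3-{[(Z)-4-methyl-2-(triethylsilyl)dodeca-2,11-dien-4-yl]peroxy}propanoate (mixed peroxyacetal, not isolated, stereoisomer mixture) | C/C([Si](CC)(CC)CC)=C/C(C)(CCCCCCC=C)OOC(OC)CC(=O)OC(C)(C)C | intermediate
9 | peroxycarbenium ion formed from 8 by loss of methoxide (not isolated) | C/C([Si](CC)(CC)CC)=C/C(C)(CCCCCCC=C)O[O+]=CCC(=O)OC(C)(C)C | intermediate
10 | tert-butyl 2-[4,6-dimethyl-6-(oct-7-en-1-yl)-3,6-dihydro-1,2-dioxin-3-yl]acetate (all four stereoisomers, no configuration specified) | CC1(CCCCCCC=C)C=C(C)C(CC(=O)OC(C)(C)C)OO1 | intermediate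
11 | tert-butyl 2-[(3R,6S)-4,6-dimethyl-6-(oct-7-en-1-yl)-3,6-dihydro-1,2-dioxin-3-yl]acetate | C[C@]1(CCCCCCC=C)C=C(C)[C@@H](CC(=O)OC(C)(C)C)OO1 | intermediate
12 | (3S,4R,4aS,7aR)-4-iodo-3,4a-dimethyl-3-(oct-7-en-1-yl)tetrahydrofuro[3,2-c][1,2]dioxin-6-one | C[C@]1(CCCCCCC=C)[C@H](I)[C@@]2(C)OC(=O)C[C@H]2OO1 | intermediate
13 | (3S,4aR,7aR)-3,4a-dimethyl-3-(oct-7-en-1-yl)tetrahydrofuro[3,2-c][1,2]dioxin-6-one | C[C@]1(CCCCCCC=C)C[C@@]2(C)OC(=O)C[C@H]2OO1 | intermediate
14 | 4,4,5,5-tetramethyl-2-vinyl-1,3,2-dioxaborolane | C=CB1OC(C)(C)C(C)(C)O1 | starting material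
15 | (3S,4aR,7aR)-3,4a-dimethyl-3-[(E)-8-(4,4,5,5-tetramethyl-1,3,2-dioxaborolan-2-yl)oct-7-en-1-yl]tetrahydrofuro[3,2-c][1,2]dioxin-6-one | C[C@]1(CCCCCC/C=C/B3OC(C)(C)C(C)(C)O3)C[C@@]2(C)OC(=O)C[C@H]2OO1 | intermediate
16 | (E)-(2-bromovinyl)benzene | Br/C=C/c1ccccc1 | starting material
17 | plakortolide Q, (3S,4aR,7aR)-3,4a-dimethyl-3-[(7E,9E)-10-phenyldeca-7,9-dien-1-yl]tetrahydrofuro[3,2-c][1,2]dioxin-6-one | C[C@]1(CCCCCC/C=C/C=C/c2ccccc2)C[C@@]2(C)OC(=O)C[C@H]2OO1 | target

Total step count: 9. Longest linear sequence: 8 (steps 1, 2, 4, 5, 6, 7, 8, 9).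

Steps most likely to fail

Step 4 (the proposed annulation). The hydroperoxy acetal or the newly formed tertiary allylic peroxide may fragment under the acid instead of closing the ring, and protodesilylation of the vinylsilane may outpace C–C bond formation. The fallback uses known chemistry, singlet-oxygen [4+2] cycloaddition to a 1,3-diene; it sets out from 3 and comes back at 10. Meyer–Schuster rearrangement of 3 (Ph3PAuNTf2 cat., wet toluene/MeOH) gives (E)-4-methyldodeca-3,11-dien-2-one F1. Vinylmagnesium bromide adds 1,2 to give (E)-3,5-dimethyltrideca-1,4,12-trien-3-ol F2, and Boc2O/n-BuLi gives its tert-butyl carbonate F3. Pd(OAc)2/PPh3-catalysed decarboxylative carbonylation (CO, THF, 50 °C) at the unsubstituted allyl terminus gives tert-butyl (3E,5E)-4,6-dimethyltetradeca-3,5,13-trienoate F4. Photo-oxygenation (O2, tetraphenylporphyrin, visible light, CH2Cl2, 0 °C) then gives 10. Because the addition is suprafacial to the E,E-diene, only the racemic cis (3R*,6S*) diastereomer should form, and step 5 follows unchanged.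

Step 7. The C5 radical sits next to the peroxide-bearing C6 and may close onto oxygen, giving an epoxide and breaking the O–O bond before it is reduced. The fallback avoids both the iodide and the radical; it sets out from 11 and comes back at 13. The tert-butyl ester is cleaved with TMSOTf/2,6-lutidine and aqueous work-up to 2-[(3R,6S)-4,6-dimethyl-6-(oct-7-en-1-yl)-3,6-dihydro-1,2-dioxin-3-yl]acetic acid F5. Acid-catalysed Markovnikov hydrolactonisation (TfOH 5 mol %, CH2Cl2, −40 °C) then closes F5 to 13: protonation at C5 gives the tertiary C4 cation, which the carboxyl group captures on the face of its own arm.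

Step 9. Zerovalent palladium may insert into or reduce the O–O bond, and the aqueous base may open the lactone or trigger β-elimination of the peroxide from C3. The fallback replaces cross-coupling by olefination; it sets out from 13 and comes back at 17. Ozonolysis of the terminal alkene (O3, CH2Cl2, −78 °C; Me2S) gives 7-[(3S,4aR,7aR)-3,4a-dimethyl-6-oxotetrahydrofuro[3,2-c][1,2]dioxin-3-yl]heptanal F6. Horner–Wadsworth–Emmons reaction with the lithium anion of diethyl cinnamylphosphonate (LiHMDS, THF, −78 °C) then gives 17 as the E,E-diene.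

Further compounds
F1 | step 4 | (E)-4-methyldodeca-3,11-dien-2-one | CC(=O)/C=C(\C)CCCCCCC=C
F2 | step 4 | (E)-3,5-dimethyltrideca-1,4,12-trien-3-ol (racemic) | C=CC(C)(O)/C=C(\C)CCCCCCC=C
F3 | step 4 | tert-butyl (E)-3,5-dimethyltrideca-1,4,12-trien-3-yl carbonate (racemic) | C=CC(C)(OC(=O)OC(C)(C)C)/C=C(\C)CCCCCCC=C
F4 | step 4 | tert-butyl (3E,5E)-4,6-dimethyltetradeca-3,5,13-trienoate | CC(C)(C)OC(=O)C/C=C(C)/C=C(\C)CCCCCCC=C
F5 | step 7 | 2-[(3R,6S)-4,6-dimethyl-6-(oct-7-en-1-yl)-3,6-dihydro-1,2-dioxin-3-yl]acetic acid | C[C@]1(CCCCCCC=C)C=C(C)[C@@H](CC(=O)O)OO1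
F6 | step 9 | 7-[(3S,4aR,7aR)-3,4a-dimethyl-6-oxotetrahydrofuro[3,2-c][1,2]dioxin-3-yl]heptanal | C[C@]1(CCCCCCC=O)C[C@@]2(C)OC(=O)C[C@H]2OO1
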